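The route rests on cutting the ring bond C1–C6, which joins the quaternary carbon C1 (methyl, side chain, C2) to the tertiary carbinol C6 of the cyclohexane. C1 with its methyl, its CH2CH2CH=C(Me) arm and C2 is the γ-carbon of a (Z)-neryl unit, so a (Z)-allylboronic acid that already carries the finished side chain is added to hept-5-yn-2-one under chiral diol catalysis. This one operation joins both fragments, creates C1 and C6 together and leaves a vinyl group as C2. The ring is then closed at C2=C3 by enyne metathesis; the C2 arm and the (Z)-enal come from a temporary Diels–Alder ring that is opened by Grob fragmentation.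

Key step: step 10

Convention: ring atoms are C1 (quaternary; CH3 and side chain), C2, C3, C4, C5 and C6 (tertiary carbinol; CH3 and O); C7 is the exocyclic carbon on C3 that bears CH3, C8 its oxygenated carbon (finally CHO); R = (3E,5S,6E,8S)-5-(tert-butyldimethylsilyloxy)-4,8,12-trimethyltrideca-3,6,11-trien-1-yl, the protected side chain on C1.

Assumption: the sense of induction of the amino alcohol in step 4 and of the binaphthol in step 10 is assigned by analogy with simple aldehydes and ketones; both antipodes are available and the antipode is used if the analogy does not hold.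

Step 1
Reactants: 1 (S)-citronellal
Product: 3 (3S)-3,7-dimethyloct-6-en-1-yne, via alkenyl nonaflate 2 (not isolated)
Conditions: C4F9SO2F (1.2 equiv), phosphazene base P2-Et [EtN=P(NMe2)2–N=P(NMe2)3] (2.3 equiv), DMF, −20 °C → rt
Reagents that add atoms: none
Why: Enol nonaflation followed by base-induced β-elimination in one flask (aldehyde-to-alkyne conversion through the alkenyl sulfonate) turns CH2CHO into C≡CH with all ten carbons kept; the methyl-bearing centre comes from (S)-citronellal, is not acidic and is retained.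

Step 2
Reactants: 4 neryl acetate
Product: 5 (2Z,6E)-8-hydroxy-3,7-dimethylocta-2,6-dien-1-yl acetate
Conditions: SeO2 (0.3 equiv), t-BuOOH (3 equiv), salicylic acid (0.1 equiv), CH2Cl2, rt
Reagents that add atoms: tert-butyl hydroperoxide, CC(C)(C)OO (terminal oxygen donor); selenium dioxide, O=[Se]=O (oxygen carrier)
Why: Selenium dioxide allylic oxidation (ene reaction, then [2,3]-sigmatropic shift) attacks the electron-rich terminal alkene at its E methyl group and spares the 2,3-alkene, which the allylic acetate deactivates; the E geometry is inherent to the mechanism and no stereocentre forms.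

Step 3
Reactants: 5 (2Z,6E)-8-hydroxyneryl acetate
Product: 6 (2Z,6E)-3,7-dimethyl-8-oxoocta-2,6-dien-1-yl acetate
Conditions: activated MnO2 (15 equiv), CH2Cl2, rt
Reagents that add atoms: none
Why: Manganese dioxide oxidises only allylic alcohols, so the E enal forms without touching the acetate or the Z alkene.

Step 4
Reactants: 3 (3S)-3,7-dimethyloct-6-en-1-yne + 6 (2Z,6E)-8-oxoneryl acetate
Product: 9 (2Z,6E,8S,9E,11S)-8-hydroxy-3,7,11,15-tetramethylhexadeca-2,6,9,14-tetraen-1-yl acetate, via alkenylborane 7 (not isolated), via alkenylzinc 8 (not isolated)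
Conditions: alkyne 3 (1.5 equiv), Cy2BH (1.5 equiv), toluene, 0 °C → rt; Me2Zn (1.6 equiv), −78 °C; (2S)-(−)-3-exo-morpholinoisoborneol (10 mol %); enal 6 (1.0 equiv), −20 → 0 °C; aq. NH4Cl
Reagents that add atoms: none
Why: Syn hydroboration of the terminal alkyne fixes the E alkene, boron-to-zinc exchange gives the alkenylzinc, and its amino-alcohol-catalysed asymmetric 1,2-addition to the enal is steered by the ligand to the Si face of the aldehyde, which sets the carbinol as S; the acetate is inert to the organozinc at or below 0 °C.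

Step 5
Reactants: 9 dienol acetate
Product: 10 (2Z,6E,8S,9E,11S)-8-(tert-butyldimethylsilyloxy)-3,7,11,15-tetramethylhexadeca-2,6,9,14-tetraen-1-yl acetate
Conditions: TBSCl (1.3 equiv), imidazole (2.5 equiv), DMF, rt
Reagents that add atoms: tert-butyldimethylsilyl chloride, CC(C)(C)[Si](C)(C)Cl
Why: Silylation of the secondary alcohol protects the doubly allylic carbinol against ionisation in step 7 and against oxidation in step 20; no stereocentre is touched.

Step 6
Reactants: 10 silyl ether acetate
Product: 11 (2Z,6E,8S,9E,11S)-8-(tert-butyldimethylsilyloxy)-3,7,11,15-tetramethylhexadeca-2,6,9,14-tetraen-1-ol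
Conditions: K2CO3 (0.2 equiv), MeOH, 0 °C → rt
Reagents that add atoms: none
Why: Base-catalysed transesterification with methanol removes the acetate and leaves the silyl ether and all alkene geometries as they are.

Step 7
Reactants: 11 (Z)-allylic alcohol
Product: 12 [(2Z,6E,8S,9E,11S)-8-(tert-butyldimethylsilyloxy)-3,7,11,15-tetramethylhexadeca-2,6,9,14-tetraen-1-yl]boronic acid
Conditions: B2(OH)4 (1.3 equiv), [Pd(MeCN)4](BF4)2 (3 mol %), DMSO/MeOH, rt, argon; extractive isolation under argon, used at once
Reagents that add atoms: tetrahydroxydiboron, OB(O)B(O)O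
Why: Palladium-catalysed direct borylation of the allylic alcohol through an η3-allylpalladium intermediate places boron on the unsubstituted terminus and keeps the Z geometry of the trisubstituted alkene, as in the conversion of nerol into nerylboronic acid; the silyl ether and the other alkenes are not activated.

Step 8
Reactants: 13 ethyl acetoacetate + 14 1-bromobut-2-yne
Product: 15 ethyl 2-acetylhex-4-ynoate (racemic)
Conditions: NaOEt (1.0 equiv), ketoester 13 in 1.5-fold excess over bromide 14, EtOH, 0 °C → reflux
Reagents that add atoms: none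
Why: Acetoacetic ester alkylation, in which the stabilised enolate displaces the propargylic bromide (SN2) and the excess of 13 suppresses dialkylation; the stereocentre formed is lost in step 9.

Step 9
Reactants: 15 ethyl 2-acetylhex-4-ynoate
Product: 17 hept-5-yn-2-one, via 2-acetylhex-4-ynoic acid 16 (not isolated)
Conditions: aq. NaOH (1.2 equiv), rt; HCl to pH 1; 60 °C
Reagents that add atoms: none
Why: Saponification and thermal decarboxylation of the β-keto acid (acetoacetic ester ketone synthesis) leave the methyl ketone; the internal alkyne is inert.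

Step 10
Reactants: 12 (Z)-allylboronic acid + 17 hept-5-yn-2-one
Product: 18 (6S,7S,10E,12S,13E,15S)-12-(tert-butyldimethylsilyloxy)-7-ethenyl-6,7,11,15,19-pentamethylicosa-10,13,18-trien-2-yn-6-ol
Conditions: ketone 17 (2 equiv), (S)-3,3'-dibromo-1,1'-bi-2-naphthol (20 mol %), t-BuOH (3 equiv), 3 Å molecular sieves, toluene, 0 °C → rt, argon; aqueous work-up
Reagents that add atoms: none
Why: Chiral-diol-catalysed allylboration of a ketone: the boronic acid exchanges hydroxyl for the binaphthol, the ketone oxygen binds boron, and the γ-carbon (future C1) attacks the carbonyl carbon (future C6) through a closed six-membered chair with allylic transposition, which leaves the vinyl group that becomes C2. The closest known reaction type is the binaphthol-catalysed addition of geranyl- and nerylboronic acids to ketones, which builds a quaternary carbon next to a tertiary carbinol; no ring is closed in this step. The relation of C1 to C6 follows from the Z alkene, which places the homoallylic chain axial and the γ-methyl equatorial, together with the ketone methyl axial and its pentynyl arm equatorial; the absolute sense (both centres S) is imposed by the diol on boron, the remote side-chain centres having no influence. The step needs discrimination of methyl from the CH2CH2C≡CMe arm and the choice of one of the two mirror-image chairs, which the small size of methyl and the catalyst are to secure. Chemoselectivity is not in question, because the alkyne, the silyl ether and the isolated alkenes do not react with boron, and the quaternary carbon arises by transposition, not by substitution at a hindered centre.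

Step 11
Reactants: 18 enyne alcohol
Product: 19 (1S,6S)-1,6-dimethyl-3-(prop-1-en-2-yl)-1-R-cyclohex-2-en-6-ol
Conditions: (H2IMes)(PCy3)Cl2Ru=CHPh (second-generation Grubbs catalyst, 7 mol %), ethylene (1 atm), toluene (0.005 M), 70 °C
Reagents that add atoms: none
Why: Ring-closing enyne metathesis of the 1,7-enyne in the exo mode: under ethylene the ruthenium methylidene adds to the alkyne and the vinylcarbene closes onto the C2 vinyl group, which gives the six-membered ring with C2=C3 and the 2-propenyl group on C3; no stereocentre is touched, and the branched or trisubstituted side-chain alkenes should react more slowly.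

Step 12
Reactants: 19 semicyclic diene
Product: 21 (1S,6S)-3-[(2RS)-1-hydroxypropan-2-yl]-1,6-dimethyl-1-R-cyclohex-2-en-6-ol, via B-alkyl-9-BBN adduct 20 (not isolated)
Conditions: 9-BBN (2.5 equiv), THF, 0 °C → rt; aq. NaOH, 30% H2O2, 0 °C
Reagents that add atoms: hydrogen peroxide, OO
Why: Hydroboration–oxidation with 9-BBN selects the 1,1-disubstituted terminus of the diene over the trisubstituted and the doubly branched disubstituted alkenes and puts boron on CH2; C7 forms as a mixture of epimers, which is irrelevant because C7 becomes trigonal in step 14.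

Step 13
Reactants: 21 primary alcohol
Product: 22 (2RS)-2-[(1S,6S)-6-hydroxy-1,6-dimethyl-1-R-cyclohex-2-en-3-yl]propanal
Conditions: Dess–Martin periodinane (1.3 equiv), NaHCO3 (5 equiv), CH2Cl2, 0 °C; used crude
Reagents that add atoms: none
Why: Buffered periodinane oxidation gives the β,γ-unsaturated aldehyde without migration of the double bond into conjugation; the tertiary alcohol cannot be oxidised.

Step 14
Reactants: 22 β,γ-unsaturated aldehyde
Product: 23 (1S,6S)-1,6-dimethyl-1-R-6-(trimethylsilyloxy)-3-[(1E)-1-(trimethylsilyloxy)prop-1-en-2-yl]cyclohex-2-ene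
Conditions: Me3SiOTf (2.6 equiv), Et3N (5 equiv), CH2Cl2, −78 → 0 °C; non-aqueous work-up, used at once
Reagents that add atoms: trimethylsilyl trifluoromethanesulfonate, C[Si](C)(C)OS(=O)(=O)C(F)(F)F
Why: Soft enolisation and O-silylation of the α-branched aldehyde gives the 1-silyloxy diene, with E favoured because the silyloxy group sits cis to methyl and not to the cyclohexenyl group; the tertiary alcohol is silylated at the same time and C7 loses its stereocentre.

Step 15
Reactants: 23 silyl dienol ether + 24 methyl acrylate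
Product: 25 endo Diels–Alder adduct: methyl 4,7,8-trimethyl-8-R-3,7-bis(trimethylsilyloxy)-1,2,3,5,6,7,8,8a-octahydronaphthalene-2-carboxylate (naphthalene numbering; C8a is ring C2; ester cis to the 3-silyloxy group; both trans to H-8a; ring C1/C2/C6 are S/R/S)
Conditions: methyl acrylate in tenfold excess, butylated hydroxytoluene (trace, radical inhibitor), toluene, sealed tube, 110 °C
Reagents that add atoms: none
Why: Diels–Alder cycloaddition of the 1-silyloxy diene, ortho-regioselective (acrylate CH2 to C2, ester carbon next to C8), a pure addition in which every atom of both partners is kept; C2 is set by approach anti to the pseudoaxial C1 side chain on the face of the C6 oxygen, where only an axial oxygen and not a methyl group is syn-axial to the forming bond, and the endo/exo ratio does not matter because both temporary centres are erased in step 18.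

Step 16
Reactants: 25 Diels–Alder adduct
Product: 27 triol with CH2OH in place of CO2Me and free hydroxyls on C8 and C6, via bis(trimethylsilyl) primary alcohol 26 (not isolated)
Conditions: LiAlH4, THF, 0 °C; H2O/aq. NaOH work-up; crude in MeOH, K2CO3 (0.3 equiv), rt
Reagents that add atoms: none
Why: Hydride reduction of the ester to the primary alcohol, then base-catalysed methanolysis of both trimethylsilyl ethers, which leaves the tert-butyldimethylsilyl ether intact; no stereocentre changes.

Step 17
Reactants: 27 triol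
Product: 28 primary p-toluenesulfonate of 27
Conditions: TsCl (1.2 equiv), Et3N (2 equiv), 4-(dimethylamino)pyridine (0.1 equiv), CH2Cl2, 0 °C
Reagents that add atoms: p-toluenesulfonyl chloride, Cc1ccc(cc1)S(Cl)(=O)=O
Why: Sulfonylation selects the primary hydroxyl over the hindered secondary allylic and the tertiary hydroxyl.

Step 18
Reactants: 28 monotosylate
Product: 29 (2Z)-2-[(1S,2R,6S)-6-hydroxy-1,6-dimethyl-2-(prop-2-en-1-yl)-1-R-cyclohex-3-ylidene]propanal
Conditions: KOt-Bu (2.5 equiv), THF, 0 °C
Reagents that add atoms: none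
Why: Grob fragmentation: the C8 alkoxide expels tosylate across the C8–C bond, which is favoured over oxetane closure because C8 is allylic and a conjugated aldehyde results; since C3=C7 was endocyclic in the temporary ring the aldehyde emerges cis to C2 (Z), C2 is untouched, and both epimers at the tosyloxymethyl carbon converge on the same product.

Step 19
Reactants: 29 (Z)-enal with allyl group on C2
Product: 31 (1S,2R,6S)-2-(3-hydroxypropyl)-3-[(2Z)-1-hydroxypropan-2-ylidene]-1,6-dimethyl-1-R-cyclohexan-6-ol, via bis-borylated intermediate 30 (not isolated)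
Conditions: 9-BBN (4 equiv), THF, 0 °C → rt; aq. NaOH, 30% H2O2, 0 °C
Reagents that add atoms: hydrogen peroxide, OO
Why: 9-BBN acts twice, reducing the conjugated aldehyde 1,2 to the allylic alcohol and hydroborating the monosubstituted alkene anti-Markovnikov far faster than the tri- and tetrasubstituted alkenes, so oxidation gives the diol with C2 and the Z geometry untouched.

Step 20
Reactants: 31 diol
Product: 32 (2Z)-2-[(1S,2R,6S)-6-hydroxy-2-(3-hydroxypropyl)-1,6-dimethyl-1-R-cyclohex-3-ylidene]propanal
Conditions: activated MnO2 (20 equiv), CH2Cl2, rt, dark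
Reagents that add atoms: none
Why: Manganese dioxide oxidises the allylic alcohol back to the (Z)-enal and leaves the saturated primary and the tertiary alcohol alone, while the doubly allylic side-chain carbinol is still masked as its silyl ether.

Step 21
Reactants: 32 silyl-protected target
Product: 33 target CNP0323596.2
Conditions: Bu4NF (3 equiv), AcOH (3 equiv), THF, 0 °C → rt
Reagents that add atoms: none
Why: Buffered fluoride desilylation frees the doubly allylic carbinol without acid, which would ionise it, and without strong base, which would deconjugate or isomerise the enal.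

Compound list
1 | (S)-citronellal, (3S)-3,7-dimethyloct-6-enal | CC(C)=CCC[C@H](C)CC=O | starting material
2 | (3S)-3,7-dimethylocta-1,6-dien-1-yl nonafluorobutane-1-sulfonate (E/Z mixture, in situ) | CC(C)=CCC[C@H](C)C=COS(=O)(=O)C(F)(F)C(F)(F)C(F)(F)C(F)(F)F | intermediate
3 | (3S)-3,7-dimethyloct-6-en-1-yne | CC(C)=CCC[C@H](C)C#C | intermediate
4 | neryl acetate, (2Z)-3,7-dimethylocta-2,6-dien-1-yl acetate | CC(C)=CCC/C(C)=C\COC(C)=O | starting material
5 | (2Z,6E)-8-hydroxy-3,7-dimethylocta-2,6-dien-1-yl acetate | OC/C(C)=C/CC/C(C)=C\COC(C)=O | intermediate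
6 | (2Z,6E)-3,7-dimethyl-8-oxoocta-2,6-dien-1-yl acetate | O=C/C(C)=C/CC/C(C)=C\COC(C)=O | intermediate
7 | dicyclohexyl[(1E,3S)-3,7-dimethylocta-1,6-dien-1-yl]borane (in situ) | CC(C)=CCC[C@H](C)/C=C/B(C1CCCCC1)C1CCCCC1 | intermediate
8 | [(1E,3S)-3,7-dimethylocta-1,6-dien-1-yl](methyl)zinc (in situ) | CC(C)=CCC[C@H](C)/C=C/[Zn]C | intermediate
9 | (2Z,6E,8S,9E,11S)-8-hydroxy-3,7,11,15-tetramethylhexadeca-2,6,9,14-tetraen-1-yl acetate | CC(C)=CCC[C@H](C)/C=C/[C@H](O)/C(C)=C/CC/C(C)=C\COC(C)=O | intermediate
10 | (2Z,6E,8S,9E,11S)-8-(tert-butyldimethylsilyloxy)-3,7,11,15-tetramethylhexadeca-2,6,9,14-tetraen-1-yl acetate | CC(C)=CCC[C@H](C)/C=C/[C@H](O[Si](C)(C)C(C)(C)C)/C(C)=C/CC/C(C)=C\COC(C)=O | intermediate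
11 | (2Z,6E,8S,9E,11S)-8-(tert-butyldimethylsilyloxy)-3,7,11,15-tetramethylhexadeca-2,6,9,14-tetraen-1-ol | CC(C)=CCC[C@H](C)/C=C/[C@H](O[Si](C)(C)C(C)(C)C)/C(C)=C/CC/C(C)=C\CO | intermediate
12 | [(2Z,6E,8S,9E,11S)-8-(tert-butyldimethylsilyloxy)-3,7,11,15-tetramethylhexadeca-2,6,9,14-tetraen-1-yl]boronic acid | CC(C)=CCC[C@H](C)/C=C/[C@H](O[Si](C)(C)C(C)(C)C)/C(C)=C/CC/C(C)=C\CB(O)O | intermediate
13 | ethyl acetoacetate | CCOC(=O)CC(C)=O | starting material
14 | 1-bromobut-2-yne | CC#CCBr | starting material
15 | ethyl 2-acetylhex-4-ynoate (racemic) | CCOC(=O)C(CC#CC)C(C)=O | intermediate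
16 | 2-acetylhex-4-ynoic acid (in situ) | CC#CCC(C(C)=O)C(=O)O | intermediate
17 | hept-5-yn-2-one | CC#CCCC(C)=O | intermediate
18 | (6S,7S,10E,12S,13E,15S)-12-(tert-butyldimethylsilyloxy)-7-ethenyl-6,7,11,15,19-pentamethylicosa-10,13,18-trien-2-yn-6-ol | CC(C)=CCC[C@H](C)/C=C/[C@H](O[Si](C)(C)C(C)(C)C)/C(C)=C/CC[C@@](C)(C=C)[C@@](C)(O)CCC#CC | intermediate
19 | (1S,6S)-1,6-dimethyl-3-(prop-1-en-2-yl)-1-R-cyclohex-2-en-6-ol | CC(C)=CCC[C@H](C)/C=C/[C@H](O[Si](C)(C)C(C)(C)C)/C(C)=C/CC[C@@]1(C)C=C(C(C)=C)CC[C@]1(C)O | intermediate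
20 | B-alkyl-9-borabicyclo[3.3.1]nonane adduct of 19, boron on C8 (C7 epimers, in situ) | CC(C)=CCC[C@H](C)/C=C/[C@H](O[Si](C)(C)C(C)(C)C)/C(C)=C/CC[C@@]1(C)C=C(C(C)CB2C3CCCC2CCC3)CC[C@]1(C)O | intermediate
21 | (1S,6S)-3-[(2RS)-1-hydroxypropan-2-yl]-1,6-dimethyl-1-R-cyclohex-2-en-6-ol | CC(C)=CCC[C@H](C)/C=C/[C@H](O[Si](C)(C)C(C)(C)C)/C(C)=C/CC[C@@]1(C)C=C(C(C)CO)CC[C@]1(C)O | intermediate
22 | (2RS)-2-[(1S,6S)-6-hydroxy-1,6-dimethyl-1-R-cyclohex-2-en-3-yl]propanal | CC(C)=CCC[C@H](C)/C=C/[C@H](O[Si](C)(C)C(C)(C)C)/C(C)=C/CC[C@@]1(C)C=C(C(C)C=O)CC[C@]1(C)O | intermediate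
23 | (1S,6S)-1,6-dimethyl-1-R-6-(trimethylsilyloxy)-3-[(1E)-1-(trimethylsilyloxy)prop-1-en-2-yl]cyclohex-2-ene | CC(C)=CCC[C@H](C)/C=C/[C@H](O[Si](C)(C)C(C)(C)C)/C(C)=C/CC[C@@]1(C)C=C(/C(C)=C/O[Si](C)(C)C)CC[C@]1(C)O[Si](C)(C)C | intermediate
24 | methyl acrylate | C=CC(=O)OC | starting material
25 | endo Diels–Alder adduct: methyl 4,7,8-trimethyl-8-R-3,7-bis(trimethylsilyloxy)-1,2,3,5,6,7,8,8a-octahydronaphthalene-2-carboxylate (new ring C2–CH2–CH(CO2Me)–C8H(OSiMe3)–C7(Me)=C3; ester and silyloxy cis, both trans to H on ring C2; ring C1 S, C2 R, C6 S) | CC(C)=CCC[C@H](C)/C=C/[C@H](O[Si](C)(C)C(C)(C)C)/C(C)=C/CC[C@@]1(C)[C@@H]2C[C@H](C(=O)OC)[C@H](O[Si](C)(C)C)C(C)=C2CC[C@]1(C)O[Si](C)(C)C | intermediate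
26 | primary alcohol from 25 (CH2OH for CO2Me, both trimethylsilyl ethers kept, in situ) | CC(C)=CCC[C@H](C)/C=C/[C@H](O[Si](C)(C)C(C)(C)C)/C(C)=C/CC[C@@]1(C)[C@@H]2C[C@H](CO)[C@H](O[Si](C)(C)C)C(C)=C2CC[C@]1(C)O[Si](C)(C)C | intermediate
27 | triol: CH2OH and C8–OH cis on the temporary ring, free C6–OH | CC(C)=CCC[C@H](C)/C=C/[C@H](O[Si](C)(C)C(C)(C)C)/C(C)=C/CC[C@@]1(C)[C@@H]2C[C@H](CO)[C@H](O)C(C)=C2CC[C@]1(C)O | intermediate
28 | primary p-toluenesulfonate of 27 | CC(C)=CCC[C@H](C)/C=C/[C@H](O[Si](C)(C)C(C)(C)C)/C(C)=C/CC[C@@]1(C)[C@@H]2C[C@H](COS(=O)(=O)c3ccc(C)cc3)[C@H](O)C(C)=C2CC[C@]1(C)O | intermediate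
29 | (2Z)-2-[(1S,2R,6S)-6-hydroxy-1,6-dimethyl-2-(prop-2-en-1-yl)-1-R-cyclohex-3-ylidene]propanal | CC(C)=CCC[C@H](C)/C=C/[C@H](O[Si](C)(C)C(C)(C)C)/C(C)=C/CC[C@@]1(C)[C@H](CC=C)/C(=C(/C)C=O)CC[C@]1(C)O | intermediate
30 | 29 after reduction and hydroboration: O-(9-borabicyclononyl) allylic borinate and terminal B-alkyl-9-borabicyclononane (in situ) | CC(C)=CCC[C@H](C)/C=C/[C@H](O[Si](C)(C)C(C)(C)C)/C(C)=C/CC[C@@]1(C)[C@H](CCCB2C3CCCC2CCC3)/C(=C(/C)COB2C3CCCC2CCC3)CC[C@]1(C)O | intermediate
31 | (1S,2R,6S)-2-(3-hydroxypropyl)-3-[(2Z)-1-hydroxypropan-2-ylidene]-1,6-dimethyl-1-R-cyclohexan-6-ol | CC(C)=CCC[C@H](C)/C=C/[C@H](O[Si](C)(C)C(C)(C)C)/C(C)=C/CC[C@@]1(C)[C@H](CCCO)/C(=C(/C)CO)CC[C@]1(C)O | intermediate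
32 | (2Z)-2-[(1S,2R,6S)-6-hydroxy-2-(3-hydroxypropyl)-1,6-dimethyl-1-R-cyclohex-3-ylidene]propanal | CC(C)=CCC[C@H](C)/C=C/[C@H](O[Si](C)(C)C(C)(C)C)/C(C)=C/CC[C@@]1(C)[C@H](CCCO)/C(=C(/C)C=O)CC[C@]1(C)O | intermediate
33 | CNP0323596.2: 32 with free (5S)-hydroxyl in the side chain | CC(C)=CCC[C@H](C)/C=C/[C@H](O)/C(C)=C/CC[C@@]1(C)[C@H](CCCO)/C(=C(/C)C=O)CC[C@]1(C)O | target

Total steps: 21. Longest linear sequence: 18 steps (from neryl acetate 4: steps 2–7 and 10–21); the alkyne 3 takes one step and the ketone 17 two steps.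

Steps most likely to fail

Step 15. The thermal cycloaddition must form a bond at the neopentyl diene terminus C2, so it may be slow enough for the silyl dienol ether to decay, and the dienophile may add to both faces of the diene and give C2 epimers. The fallback replaces substrate control by reagent control and sets out from 23. At −78 °C in CH2Cl2, 23 is combined with the chelate of (R)-3-acryloyl-4-benzyloxazolidin-2-one and Et2AlCl (1.5 equiv). The activated dienophile reacts far below the temperature of step 15, and the endo mode together with the shielded face of the auxiliary fixes the configuration at the acyl-bearing carbon and, through it, the diene face. This should give the imide adduct F1. Reductive removal of the auxiliary with LiBH4 (THF, MeOH, 0 °C) leads to alcohol 26, where the route is rejoined (methanolysis to 27 as in step 16).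

Step 11. A ruthenium alkylidene formed on the C2 vinyl group may close a cyclopentene onto the trisubstituted alkene of the side chain, which would cut the chain off, or the hindered vinyl group may not be engaged at all. The fallback uses π-acid catalysis instead of carbene metathesis and sets out from 18. The tertiary hydroxyl is silylated (Me3SiOTf, 2,6-lutidine, CH2Cl2, −78 °C) to the enyne silyl ether F2, so that the oxygen cannot add to the activated alkyne. A cationic monovalent gold complex, [(2-biphenylyl)(t-Bu)2PAu(NCMe)]SbF6 (3 mol %) in CH2Cl2 at rt, should then bring about the exo single-cleavage skeletal rearrangement of the 1,7-enyne through a cyclopropyl gold carbene. This path involves only the alkyne and the one alkene that can reach it in a six-membered ring, and leads to the diene silyl ether F3. Bu4NF/AcOH (THF, 0 °C) returns 19.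

Step 10. The chair may discriminate poorly between methyl and the pentynyl arm of the ketone (C6 epimers), or the diol may turn over slowly with so large a boronic acid, so that the unselective background addition takes over. The fallback uses a stoichiometric chiral boron reagent instead of catalysis and sets out from 12. Condensation with one equivalent of (S)-3,3'-bis(trifluoromethyl)-1,1'-bi-2-naphthol (toluene, 3 Å molecular sieves, rt) gives the cyclic binaphthol boronate F4, in which every allyl group is transferred from a chiral boron centre. Ketone 17 is added at −78 → −40 °C; hydrolytic work-up gives 18 and returns the binaphthol.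

Further compounds
F1 | step 15 | endo imide adduct: 25 with (4R)-4-benzyl-2-oxo-oxazolidin-3-ylcarbonyl in place of CO2Me | CC(C)=CCC[C@H](C)/C=C/[C@H](O[Si](C)(C)C(C)(C)C)/C(C)=C/CC[C@@]1(C)[C@@H]2C[C@H](C(=O)N3[C@H](Cc4ccccc4)COC3=O)[C@H](O[Si](C)(C)C)C(C)=C2CC[C@]1(C)O[Si](C)(C)C
F2 | step 11 | trimethylsilyl ether of enyne 18 at the tertiary hydroxyl | CC(C)=CCC[C@H](C)/C=C/[C@H](O[Si](C)(C)C(C)(C)C)/C(C)=C/CC[C@@](C)(C=C)[C@@](C)(O[Si](C)(C)C)CCC#CC
F3 | step 11 | trimethylsilyl ether of diene 19 at C6–O | CC(C)=CCC[C@H](C)/C=C/[C@H](O[Si](C)(C)C(C)(C)C)/C(C)=C/CC[C@@]1(C)C=C(C(C)=C)CC[C@]1(C)O[Si](C)(C)C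
F4 | step 10 | cyclic boronate of 12 with (S)-3,3'-bis(trifluoromethyl)-1,1'-bi-2-naphthol (axial chirality S, not shown in the SMILES) | CC(C)=CCC[C@H](C)/C=C/[C@H](O[Si](C)(C)C(C)(C)C)/C(C)=C/CC/C(C)=C\CB1Oc2c(C(F)(F)F)cc3ccccc3c2-c2c(O1)c(C(F)(F)F)cc1ccccc21
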